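**Retrosynthetic overview**
1. Target 14 ⇐ cleavage of one of the two equivalent vinylogous methyl esters of the C2-symmetric bis(2-hydroxy-5-methoxy-6-methylquinone) 13.
2. 13 ⇐ bis(isopropoxyquinone) 9, by C–H methoxylation at the single free position of each ring, then de-isopropylation.
3. 9 ⇐ bis(cyclobutenedione) 5 + two isopropenyl nucleophiles: a two-fold 4π ring-opening/6π ring-closure builds both six-membered rings in the same thermolysis.
4. 5 ⇐ di-Grignard of 1,14-dibromotetradecane + two diisopropyl squarates.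
5. Ring order: the two carbocycles of the target are formed simultaneously in step 2; the four-membered rings are bought in with the squarate.

Assumption: the target has no stereocentre and no stereogenic double bond, so it is one achiral compound and nothing has to be controlled; the linker is read as (CH2)14.

Ring numbering used below for the quinones: C1=O, C2 linker, C3 O-substituent, C4=O, C5 methyl, C6 free position/OMe.

**Step 1**
Reactants: 1 1,14-dibromotetradecane; 2 diisopropyl squarate (2.6 equiv)
Product: 5 4,4'-(tetradecane-1,14-diyl)bis(3-isopropoxycyclobut-3-ene-1,2-dione), via di-Grignard reagent 3 (not isolated), via bis(cyclobutenone carbinol) 4 (not isolated)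
Conditions: Mg, THF, 60 °C; add to 2, THF, −78 °C; aq. NH4Cl; then conc. HCl (cat.), CH2Cl2, rt
Reagents that add atoms: water, O (supplies the new carbonyl oxygen in the HCl-mediated rearrangement)
Why: Grignard 1,2-addition stops at one carbonyl of each squarate because the adduct alkoxide is a deactivated vinylogous ester, and acid then ionises the tertiary carbinol and hydrolyses the resulting oxocarbenium ion with loss of isopropanol (Liebeskind–Moore squarate-to-cyclobutenedione transposition), which also erases the carbinol stereocentres of 4.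

**Step 2**
Reactants: 5; 6 isopropenylmagnesium bromide (2.4 equiv)
Product: 9 2,2'-(tetradecane-1,14-diyl)bis(3-isopropoxy-5-methyl-1,4-benzoquinone), via bis(isopropenyl carbinol) 7 (not isolated), via bis(hydroquinone) 8 (not isolated)
Conditions: 6, THF, −78 °C; aq. NH4Cl; p-xylene, 138 °C, 1 h; then Ag2O, rt
Reagents that add atoms: isopropenylmagnesium bromide (6), CC(=C)[Mg]Br
Why: The Grignard reagent adds to the ketone-like carbonyl next to C–OiPr (the other carbonyl is a vinylogous ester), and on heating each half undergoes torquoselective 4π-electrocyclic ring opening (OH outward) to a dienylketene, 6π-electrocyclisation and tautomerisation (Moore–Liebeskind ring expansion), so both benzenoid rings close in one thermolysis before Ag2O dehydrogenates them to the quinones; the carbinol stereocentres of 7 are destroyed.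

**Step 3**
Reactants: 9
Product: 11 2,2'-(tetradecane-1,14-diyl)bis(3-isopropoxy-6-methoxy-5-methyl-1,4-benzoquinone), via bis(methoxyhydroquinone) 10 (not isolated)
Conditions: ZnCl2 (anhydrous, 5 equiv), MeOH/1,2-dichloroethane 3:1, O2 (1 atm), 60 °C
Reagents that add atoms: methanol, CO
Why: Lewis-acid-promoted Michael addition of methanol occurs at C6, the only unsubstituted ring carbon and the β-position of the carbonyl that is not part of the vinylogous ester, and the electron-rich hydroquinone is reoxidised by O2 with water as the only co-product (classical ZnCl2/MeOH alkoxylation of quinones), while ipso exchange at the isopropoxy carbon is retarded by the flanking alkyl chain.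

**Step 4**
Reactants: 11
Product: 13 2,2'-(tetradecane-1,14-diyl)bis(3-hydroxy-6-methoxy-5-methyl-1,4-benzoquinone), via bis(dichloroboryl ether) 12 (not isolated)
Conditions: BCl3 (5 equiv), CH2Cl2, −78 → −20 °C; then H2O
Reagents that add atoms: none
Why: BCl3 dealkylation cleaves the secondary isopropyl vinylogous ester through SN1-like O–C(iPr) heterolysis at low temperature much faster than the methyl one, and aqueous work-up hydrolyses the boron ether to the free hydroxyquinone.

**Step 5**
Reactants: 13
Product: 14 2-hydroxy-3-[14-(2,5-dihydroxy-4-methyl-3,6-dioxocyclohexa-1,4-dien-1-yl)tetradecyl]-5-methoxy-6-methyl-1,4-benzoquinone (target)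
Conditions: NaOH (1 M aq.)/dioxane 1:1, argon, 65 °C, stopped by HPLC at about 38% conversion of the OMe groups; then 2 M HCl
Reagents that add atoms: sodium hydroxide, [Na+].[OH-]
Why: Hydroxide addition–elimination hydrolyses a vinylogous methyl ester, and because the two rings are identical and remote the outcome is statistical (about 45% of 14, about 40% of 13 recovered and recycled, about 15% over-hydrolysed tetraol, separated by their different acidity), with no stereocentre involved.

**Compound list**
1 | 1,14-dibromotetradecane | BrCCCCCCCCCCCCCCBr | starting material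
2 | diisopropyl squarate, 3,4-di(propan-2-yloxy)cyclobut-3-ene-1,2-dione | CC(C)OC1=C(OC(C)C)C(=O)C1=O | starting material
3 | tetradecane-1,14-diylbis(magnesium bromide) | Br[Mg]CCCCCCCCCCCCCC[Mg]Br | intermediate
4 | 4,4'-(tetradecane-1,14-diyl)bis[4-hydroxy-2,3-di(propan-2-yloxy)cyclobut-2-en-1-one], diastereomer mixture | CC(C)OC1=C(OC(C)C)C(O)(CCCCCCCCCCCCCCC2(O)C(OC(C)C)=C(OC(C)C)C2=O)C1=O | intermediate
5 | 4,4'-(tetradecane-1,14-diyl)bis(3-isopropoxycyclobut-3-ene-1,2-dione) | CC(C)OC1=C(CCCCCCCCCCCCCCC2=C(OC(C)C)C(=O)C2=O)C(=O)C1=O | intermediate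
6 | isopropenylmagnesium bromide (prop-1-en-2-ylmagnesium bromide) | CC(=C)[Mg]Br | starting material
7 | 2,2'-(tetradecane-1,14-diyl)bis[4-hydroxy-3-isopropoxy-4-(prop-1-en-2-yl)cyclobut-2-en-1-one], diastereomer mixture | CC(=C)C1(O)C(OC(C)C)=C(CCCCCCCCCCCCCCC2=C(OC(C)C)C(O)(C(C)=C)C2=O)C1=O | intermediate
8 | 2,2'-(tetradecane-1,14-diyl)bis(3-isopropoxy-5-methylbenzene-1,4-diol) | CC(C)Oc1c(O)c(C)cc(O)c1CCCCCCCCCCCCCCc1c(O)cc(C)c(O)c1OC(C)C | intermediate
9 | 2,2'-(tetradecane-1,14-diyl)bis(3-isopropoxy-5-methyl-1,4-benzoquinone) | CC(C)OC1=C(CCCCCCCCCCCCCCC2=C(OC(C)C)C(=O)C(C)=CC2=O)C(=O)C=C(C)C1=O | intermediate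
10 | 2,2'-(tetradecane-1,14-diyl)bis(3-isopropoxy-6-methoxy-5-methylbenzene-1,4-diol) | CC(C)Oc1c(O)c(C)c(OC)c(O)c1CCCCCCCCCCCCCCc1c(O)c(OC)c(C)c(O)c1OC(C)C | intermediate
11 | 2,2'-(tetradecane-1,14-diyl)bis(3-isopropoxy-6-methoxy-5-methyl-1,4-benzoquinone) | CC(C)OC1=C(CCCCCCCCCCCCCCC2=C(OC(C)C)C(=O)C(C)=C(OC)C2=O)C(=O)C(OC)=C(C)C1=O | intermediate
12 | 2,2'-(tetradecane-1,14-diyl)bis[3-(dichloroboryloxy)-6-methoxy-5-methyl-1,4-benzoquinone] | COC1=C(C)C(=O)C(OB(Cl)Cl)=C(CCCCCCCCCCCCCCC2=C(OB(Cl)Cl)C(=O)C(C)=C(OC)C2=O)C1=O | intermediate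
13 | 2,2'-(tetradecane-1,14-diyl)bis(3-hydroxy-6-methoxy-5-methyl-1,4-benzoquinone) | COC1=C(C)C(=O)C(O)=C(CCCCCCCCCCCCCCC2=C(O)C(=O)C(C)=C(OC)C2=O)C1=O | intermediate
14 | 2-hydroxy-3-[14-(2,5-dihydroxy-4-methyl-3,6-dioxocyclohexa-1,4-dien-1-yl)tetradecyl]-5-methoxy-6-methyl-1,4-benzoquinone (achiral) | COC1=C(C)C(=O)C(O)=C(CCCCCCCCCCCCCCC2=C(O)C(=O)C(C)=C(O)C2=O)C1=O | target

**Totals**
Total steps: 5. Longest linear sequence: 5.

Step 5 is reliable chemistry but capped by statistics (at best about half per pass); it is run to partial conversion with recycling of 13 and is not counted among the three steps below.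

**Three steps most likely to fail**

Step 3 (C–H methoxylation of a deactivated, fully donor-substituted quinone; possible slow addition or OiPr/OMe exchange). The fallback sets out from 9 and comes back at 11 by turning the C–H into a leaving group first. Br2 (CH2Cl2, 0 °C) adds across the C5=C6 bond of each ring to give the bis(5,6-dibromide) F1. Et3N then eliminates HBr to give the bis(6-bromoquinone) F2. NaOMe (2.1 equiv, MeOH/THF, −20 °C) displaces bromide by addition–elimination much faster than it can attack the hindered isopropoxy carbon, giving 11.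

Step 1 (two Grignard termini on two squarates: Wurtz coupling, incomplete di-Grignard formation, oligomers). The fallback sets out from 2 and comes back at 5, making the linker by dimerisation instead of two-directional alkylation. 8-Bromooct-1-ene is converted with Mg into oct-7-en-1-ylmagnesium bromide F3, which adds once to 2 at −78 °C to give the mono-carbinol F4. Conc. HCl in CH2Cl2 rearranges it to 3-isopropoxy-4-(oct-7-en-1-yl)cyclobut-3-ene-1,2-dione F5. Self-metathesis with second-generation Grubbs catalyst RuCl2(H2IMes)(PCy3)(=CHPh) (CH2Cl2, 40 °C, ethene swept out) gives the tetradec-7-ene-linked bis(cyclobutenedione) F6 as an E/Z mixture. H2 over RhCl(PPh3)3 (benzene, rt) saturates only the disubstituted alkene and gives 5.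

Step 2 (double addition with the required regioselectivity, then a two-fold thermal cascade). The fallback sets out from 5 and comes back at 11, bypassing 9 and step 3 while still closing both rings in one thermolysis. Lithium methoxyacetylide F7 is generated from chloroacetaldehyde dimethyl acetal with LiNEt2 (3 equiv, THF, 0 °C) and added to 5 at −78 °C to give the bis(methoxyethynyl carbinol) F8. In toluene at 110 °C each half opens to an enynylketene, which cyclises through a diradical with hydrogen transfer from the hydroxyl group (Moore rearrangement). This gives the bis(6-methoxyquinone) F9 directly, with C5 unsubstituted and no oxidant needed. Radical C–H methylation at that only free position (AcOH, AgNO3 cat., (NH4)2S2O8, MeCN/H2O, 70 °C) gives 11.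

**Further compounds**
F1 | step 3 | 2,2'-(tetradecane-1,14-diyl)bis(5,6-dibromo-3-isopropoxy-5-methylcyclohex-2-ene-1,4-dione), diastereomer mixture | CC(C)OC1=C(CCCCCCCCCCCCCCC2=C(OC(C)C)C(=O)C(C)(Br)C(Br)C2=O)C(=O)C(Br)C(C)(Br)C1=O
F2 | step 3 | 2,2'-(tetradecane-1,14-diyl)bis(6-bromo-3-isopropoxy-5-methyl-1,4-benzoquinone) | CC(C)OC1=C(CCCCCCCCCCCCCCC2=C(OC(C)C)C(=O)C(C)=C(Br)C2=O)C(=O)C(Br)=C(C)C1=O
F3 | step 1 | oct-7-en-1-ylmagnesium bromide | C=CCCCCCC[Mg]Br
F4 | step 1 | 4-hydroxy-4-(oct-7-en-1-yl)-2,3-di(propan-2-yloxy)cyclobut-2-en-1-one, racemic | CC(C)OC1=C(OC(C)C)C(O)(CCCCCCC=C)C1=O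
F5 | step 1 | 3-isopropoxy-4-(oct-7-en-1-yl)cyclobut-3-ene-1,2-dione | CC(C)OC1=C(CCCCCCC=C)C(=O)C1=O
F6 | step 1 | 4,4'-(tetradec-7-ene-1,14-diyl)bis(3-isopropoxycyclobut-3-ene-1,2-dione), E/Z mixture | CC(C)OC1=C(CCCCCCC=CCCCCCCC2=C(OC(C)C)C(=O)C2=O)C(=O)C1=O
F7 | step 2 | lithium methoxyacetylide | [Li]C#COC
F8 | step 2 | 2,2'-(tetradecane-1,14-diyl)bis[4-hydroxy-3-isopropoxy-4-(methoxyethynyl)cyclobut-2-en-1-one], diastereomer mixture | COC#CC1(O)C(OC(C)C)=C(CCCCCCCCCCCCCCC2=C(OC(C)C)C(O)(C#COC)C2=O)C1=O
F9 | step 2 | 2,2'-(tetradecane-1,14-diyl)bis(3-isopropoxy-6-methoxy-1,4-benzoquinone) | CC(C)OC1=C(CCCCCCCCCCCCCCC2=C(OC(C)C)C(=O)C=C(OC)C2=O)C(=O)C(OC)=CC1=O
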